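The target is cut at the bond between C2 of the chromone and the first carbon of the ethylene bridge. In the pyranone ring (ring C) the unit O1–C2=C3–C4=O is a vinylogous ester, so the unsubstituted C2 is the β-carbon of an enone and accepts a carbon nucleophile. One copper-catalysed conjugate addition of a 2-arylethyl Grignard reagent to 6,7-dimethoxychromone installs the whole side chain; silyl trapping and hydrolysis give the chromanone, which is dehydrogenated back to the chromone and debenzylated. The precursors are the bare chromone, made in one pot from an o-hydroxyacetophenone, and a phenethylmagnesium bromide whose phenol is masked as a benzyl ether inert to magnesium and copper.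

Key step: step 6

Remark on the chemistry: the target has no stereocentre; C2 of compounds 10 and 11 is formed racemic in step 6 and is made planar again in step 7. Compounds 1, 2 and 5 are taken as catalogue chemicals. The benzyl group is chosen because it survives LiAlH4, magnesium, the organocopper step and IBX, and is removed last without acid or base.

**Step 1**
Reactants: 1 2'-hydroxy-4',5'-dimethoxyacetophenone; 2 N,N-dimethylformamide dimethyl acetal
Product: 4 6,7-dimethoxychromone (6,7-dimethoxy-4H-chromen-4-one), via enaminone 3 (not isolated)
Conditions: 2 (1.5 equiv), toluene, 100 °C; evaporate; then conc. HCl, CH2Cl2, 40 °C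
Reagents that add atoms: N,N-dimethylformamide dimethyl acetal (compound 2), COC(OC)N(C)C
Why: Condensation of the acetyl methyl group with the formamide acetal gives the push–pull (E)-enaminone 3, and acid then drives 6-endo oxa-Michael attack of the phenol on the β-carbon followed by loss of dimethylamine (addition–elimination), the standard enaminone chromone synthesis.

**Step 2**
Reactants: 5 3-hydroxy-4-methoxyphenylacetic acid
Product: 6 benzyl 2-(3-benzyloxy-4-methoxyphenyl)acetate
Conditions: BnBr (2.3 equiv), K2CO3 (2.5 equiv), DMF, 50 °C
Reagents that add atoms: benzyl bromide, BrCc1ccccc1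
Why: Phenoxide and carboxylate are both alkylated by SN2 displacement (Williamson etherification and carboxylate O-alkylation), while K2CO3 is too weak to deprotonate the arylacetate α-position.

**Step 3**
Reactants: 6 benzyl 2-(3-benzyloxy-4-methoxyphenyl)acetate
Product: 7 2-(3-benzyloxy-4-methoxyphenyl)ethanol
Conditions: LiAlH4, THF, 0 °C → rt; Fieser work-up
Reagents that add atoms: none
Why: Hydride reduction of the ester should give the primary alcohol and benzyl alcohol (removed on silica), and aryl benzyl and aryl methyl ethers are inert to LiAlH4.

**Step 4**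
Reactants: 7 2-(3-benzyloxy-4-methoxyphenyl)ethanol
Product: 8 2-(benzyloxy)-4-(2-bromoethyl)-1-methoxybenzene
Conditions: CBr4, PPh3, CH2Cl2, 0 °C → rt
Reagents that add atoms: carbon tetrabromide, BrC(Br)(Br)Br
Why: In the Appel reaction the primary alcohol is activated as an alkoxyphosphonium ion and displaced by bromide in an SN2 step under neutral conditions that do not touch the ethers.

**Step 5**
Reactants: 8 2-(benzyloxy)-4-(2-bromoethyl)-1-methoxybenzene
Product: 9 2-(3-benzyloxy-4-methoxyphenyl)ethylmagnesium bromide (THF solution, titrated and used directly)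
Conditions: Mg turnings (I2-activated), THF, slow addition, 25–40 °C
Reagents that add atoms: magnesium, [Mg]
Why: Insertion of magnesium into a primary alkyl bromide is a standard Grignard formation; slow addition at moderate dilution should limit Wurtz coupling, and the ether groups are inert.

**Step 6**
Reactants: 4 6,7-dimethoxychromone; 9 2-(3-benzyloxy-4-methoxyphenyl)ethylmagnesium bromide
Product: 11 2-[2-(3-benzyloxy-4-methoxyphenyl)ethyl]-6,7-dimethoxychroman-4-one (racemic), via trimethylsilyl enol ether 10 (not isolated)
Conditions: CuBr·SMe2 (10 mol%), Me3SiCl (2 equiv), THF, −78 °C, slow addition of 9 (1.5 equiv), → −40 °C; then 1 M HCl, rt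
Reagents that add atoms: none
Why: Transmetalation of 9 to CuBr·SMe2 gives a monovalent alkylcopper species that binds the C2=C3 π bond of 4, adds oxidatively at C2 to a trivalent copper intermediate and reductively eliminates to form the C2–CH2 bond, while Me3SiCl captures the resulting enolate as silyl enol ether 10 and so speeds the turnover. The closest known reaction type is the copper-catalysed, chlorosilane-assisted 1,4-addition of alkyl Grignard reagents to chromones and other cyclic enones, which gives 2-alkylchroman-4-ones. No ring is closed. The new stereocentre at C2 is formed without any controlling element, hence as a racemate, and it is removed again in step 7. The step needs 1,4- over 1,2-selectivity and must avoid β-elimination of the ring oxygen from the enolate (opening of ring C); the C4 carbonyl is a vinylogous ester carbonyl further deactivated by the para 7-methoxy group, C2 and C3 carry no substituent, and silylation at −78 °C should remove the enolate before it can fragment. Mild aqueous acid should then hydrolyse 10 to the stable ketone 11, which can be chromatographed free of copper and sulfide residues before the oxidation.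

**Step 7**
Reactants: 11 2-[2-(3-benzyloxy-4-methoxyphenyl)ethyl]-6,7-dimethoxychroman-4-one
Product: 12 2-[2-(3-benzyloxy-4-methoxyphenyl)ethyl]-6,7-dimethoxy-4H-chromen-4-one
Conditions: IBX (2.0 equiv), 4-methoxypyridine N-oxide (2.0 equiv), DMSO, rt → 40 °C
Reagents that add atoms: none
Why: The ketone can enolise only toward C3, the enol is captured at the pentavalent iodine centre of IBX and the adduct breaks down with loss of the C2 hydrogen to restore the C2=C3 bond (IBX dehydrogenation of a ketone to an enone), which erases the C2 stereocentre; the N-oxide ligand allows this near room temperature, where the benzyl ether and the benzylic CH2 groups should stay untouched.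

**Step 8**
Reactants: 12 2-[2-(3-benzyloxy-4-methoxyphenyl)ethyl]-6,7-dimethoxy-4H-chromen-4-one
Product: 13 2-[2-(3-hydroxy-4-methoxyphenyl)ethyl]-6,7-dimethoxy-4H-chromen-4-one (target)
Conditions: H2 (1 atm), Pd/C (10% Pd), EtOAc/MeOH, rt, stopped at full conversion
Reagents that add atoms: none
Why: Catalytic hydrogenolysis of an aryl benzyl ether at 1 atm should be much faster than hydrogenation of the vinylogous-ester C2=C3 bond of the chromone, so the phenol should be released with ring C intact.

**Compound list**
1 | 2'-hydroxy-4',5'-dimethoxyacetophenone | CC(=O)c1cc(OC)c(OC)cc1O | starting material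
2 | N,N-dimethylformamide dimethyl acetal | COC(OC)N(C)C | starting material
3 | (E)-3-(dimethylamino)-1-(2-hydroxy-4,5-dimethoxyphenyl)prop-2-en-1-one | CN(C)/C=C/C(=O)c1cc(OC)c(OC)cc1O | intermediate
4 | 6,7-dimethoxychromone | COc1cc2occc(=O)c2cc1OC | intermediate
5 | 3-hydroxy-4-methoxyphenylacetic acid | COc1ccc(CC(=O)O)cc1O | starting material
6 | benzyl 2-(3-benzyloxy-4-methoxyphenyl)acetate | COc1ccc(CC(=O)OCc2ccccc2)cc1OCc1ccccc1 | intermediate
7 | 2-(3-benzyloxy-4-methoxyphenyl)ethanol | COc1ccc(CCO)cc1OCc1ccccc1 | intermediate
8 | 2-(benzyloxy)-4-(2-bromoethyl)-1-methoxybenzene | COc1ccc(CCBr)cc1OCc1ccccc1 | intermediate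
9 | 2-(3-benzyloxy-4-methoxyphenyl)ethylmagnesium bromide | COc1ccc(CC[Mg]Br)cc1OCc1ccccc1 | intermediate
10 | 2-[2-(3-benzyloxy-4-methoxyphenyl)ethyl]-6,7-dimethoxy-4-(trimethylsilyloxy)-2H-chromene (racemic) | COc1ccc(CCC2C=C(O[Si](C)(C)C)c3cc(OC)c(OC)cc3O2)cc1OCc1ccccc1 | intermediate
11 | 2-[2-(3-benzyloxy-4-methoxyphenyl)ethyl]-6,7-dimethoxychroman-4-one (racemic) | COc1ccc(CCC2CC(=O)c3cc(OC)c(OC)cc3O2)cc1OCc1ccccc1 | intermediate
12 | 2-[2-(3-benzyloxy-4-methoxyphenyl)ethyl]-6,7-dimethoxy-4H-chromen-4-one | COc1ccc(CCc2cc(=O)c3cc(OC)c(OC)cc3o2)cc1OCc1ccccc1 | intermediate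
13 | 2-[2-(3-hydroxy-4-methoxyphenyl)ethyl]-6,7-dimethoxy-4H-chromen-4-one | COc1ccc(CCc2cc(=O)c3cc(OC)c(OC)cc3o2)cc1O | target

**Total step count:** 8.
**Longest linear sequence:** 7 steps (steps 2–8, from 5 to 13); the chromone branch (step 1) joins at step 6.

**Steps most likely to fail**

1. Step 6. The copper-mediated 1,4-transfer to the electron-rich chromone may be slow and be outpaced by direct carbonyl attack of the Grignard reagent, or the magnesium enolate may expel the ring phenoxide and open ring C before it is silylated. The fallback builds ring C around the chain instead; it sets out from 9 and 1 and comes back to the route at 12. Grignard reagent 9 would be carboxylated (CO2, THF, −20 °C → rt, HCl work-up) to 3-(3-benzyloxy-4-methoxyphenyl)propanoic acid F1. Steglich esterification of F1 with phenol 1 (EDC·HCl, DMAP, CH2Cl2) should give 2-acetyl-4,5-dimethoxyphenyl 3-(3-benzyloxy-4-methoxyphenyl)propanoate F2. Baker–Venkataraman rearrangement (LiN(SiMe3)2, THF, −20 → 0 °C) should give 5-(3-benzyloxy-4-methoxyphenyl)-1-(2-hydroxy-4,5-dimethoxyphenyl)pentane-1,3-dione F3. Acid cyclodehydration (p-TsOH, toluene, 80 °C) should then close the pyranone to 12, so that steps 6 and 7 are both bypassed.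

2. Step 7. The dehydrogenation may stall at partial conversion, or the pentavalent iodine oxidant may also attack the electron-rich benzylic CH2 groups if the mixture has to be warmed. The fallback sets out from 11 and comes back at 12; it replaces the direct oxidation by a two-stage sequence through an isolable enol derivative. Soft enolisation of 11 (Et3SiOTf, Et3N, CH2Cl2, 0 °C) should give the triethylsilyl enol ether 2-[2-(3-benzyloxy-4-methoxyphenyl)ethyl]-6,7-dimethoxy-4-(triethylsilyloxy)-2H-chromene F4, chosen because it resists adventitious hydrolysis during solvent exchange. Saegusa–Ito oxidation of F4 (Pd(OAc)2, 1.1 equiv, MeCN, rt) should then give 12: the oxa-π-allyl complex of divalent palladium loses the C2 hydrogen by β-hydride elimination.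

3. Step 8. Over-reduction may occur: once the benzyl ether is cleaved, hydrogen may add slowly to the C2=C3 bond of ring C. The fallback sets out from 12 and comes back at 13 and makes no new compound (F0). It is a non-reductive Lewis-acid debenzylation with BCl3 and pentamethylbenzene as cation scavenger in CH2Cl2 at −78 °C, then MeOH quench; at this temperature the aryl methyl ethers should survive.

**Further compounds**
F1 | step 6 | 3-(3-benzyloxy-4-methoxyphenyl)propanoic acid | COc1ccc(CCC(=O)O)cc1OCc1ccccc1
F2 | step 6 | 2-acetyl-4,5-dimethoxyphenyl 3-(3-benzyloxy-4-methoxyphenyl)propanoate | COc1ccc(CCC(=O)Oc2cc(OC)c(OC)cc2C(C)=O)cc1OCc1ccccc1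
F3 | step 6 | 5-(3-benzyloxy-4-methoxyphenyl)-1-(2-hydroxy-4,5-dimethoxyphenyl)pentane-1,3-dione | COc1ccc(CCC(=O)CC(=O)c2cc(OC)c(OC)cc2O)cc1OCc1ccccc1
F4 | step 7 | 2-[2-(3-benzyloxy-4-methoxyphenyl)ethyl]-6,7-dimethoxy-4-(triethylsilyloxy)-2H-chromene (racemic) | COc1ccc(CCC2C=C(O[Si](CC)(CC)CC)c3cc(OC)c(OC)cc3O2)cc1OCc1ccccc1
F0 | step 8 | none | none
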